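Compare the clearing time with the time allowed before you read anything else from this flask.

| flask | left-handed substrate | right-handed substrate | gas | catalyst | remark | time |
|---|---|---|---|---|---|---|
| ash | 0.30 M | 0.30 M | 57 mM (held) | 5.8 mol% | the very flask that is asked about, followed so far |  |
| larch | 0.30 M | 0.30 M | 57 mM (held) | 12 mol% | run made earlier |  |
| flask | 0.30 M | 0.30 M | 57 mM (held) | 5.8 mol% |  | 1.5 h |

| run | time / min | left-handed substrate / % | left-handed product / % | right-handed product / % |
|---|---|---|---|---|
| ash | 3.00 | 8.2 | 42.7 | 29.5 |
| ash | 6.00 | 0.6 | 52.1 | 48.6 |
| ash | 15.0 | 2.0 | 48.8 | 47.0 |
| ash | 40.0 | 0.3 | 51.8 | 49.3 |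
| larch | 3.00 | 5.0 | 44.8 | 33.7 |
| larch | 6.00 | 0 | 50.0 | 48.5 |
| larch | 15.0 | 0 | 51.4 | 48.6 |
| larch | 40.0 | 0 | 52.4 | 50.3 |

(readings scatter by 1 percentage point)

- catalyst is single-handed; left-handed substrate and right-handed substrate are mirror images of each other, charged as a racemate, each of them at the stated concentration
- at the start none of the gas is in solution
- the reaction counts as stopped when no species that holds the left-handed substrate and right-handed substrate together changes by six tenths of a point or more over the second half of the time

1. the state of affairs at 1.5 h: stopped, and by what, or still going (forward and back rates have come level / all of the left-handed substrate has reacted / no working catalyst is left / it is still moving)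
2. part of the left-handed substrate and right-handed substrate together gone at 1.5 h
3. the left-handed product standing at 1.5 h, as a percentage of the left-handed substrate and right-handed substrate together charged
4. the right-handed product standing at 1.5 h, as a percentage of the left-handed substrate and right-handed substrate together charged

1. Fastest rung. In the ash run, 42.7 % left-handed product and 29.5 % right-handed product stand at 3.00 min. At that pace the charge lasts 4.16 min: this is the clearing time, the time the whole charge needs at the average pace up to the first reading.

2. Same rung, larch run. With twice the catalyst, the larch run's clearing time is 3.82 min, shorter by a factor of 1.09.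

3. Middle rung. At 6.00 min, left-handed substrate reads 0.6 % in the ash run and 0 % in the larch run, against a scatter of 1 percentage point. The two products together read 101 % there in the ash run, 95.8 % at 15.0 min and 101 % at 40.0 min, so the ash run shows no steady drift over that stretch.

4. Slowest rung. The asked 1.5 h is 21.7 clearing times, far longer than the one clearing time read from the ash run. My reckoning is that the left-handed substrate has reacted and the products stand at their late readings.

5. The forecast gives all of the left-handed substrate has reacted, with conversion 99.8 %, left-handed product 51 % and right-handed product 48.9 %. It reasons: “There is therefore no sign of an equilibrium residue, and no stall from catalyst death.”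

6. The flask gives all of the left-handed substrate has reacted, with conversion 100 %, left-handed product 51.5 % and right-handed product 48.5 %.

    reagent + catalyst + left-handed substrate → catalyst + left-handed product (k = 85.0 M⁻² s⁻¹)
    reagent + catalyst + right-handed substrate → catalyst + right-handed product (k = 43.0 M⁻² s⁻¹)
    left-handed substrate ⇌ right-handed substrate (k = 6.50 × 10⁻⁴ s⁻¹)
    gas ⇌ reagent, rate k4*(csat - [reagent]) (kL = 0.0490 s⁻¹)

The flask holds left-handed product at 51.5 % because right-handed substrate has its own route to right-handed product; the same flask without that step ends at 98.4 % left-handed product. Over the second half of the 21.7 clearing times, the flask's largest change is 0 points. The same flask left until 40 min has 9.62 clearing times behind it, and there left-handed substrate stands at 0 %, left-handed product at 51.5 % and right-handed product at 48.5 %.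

(The earlier runs and the new flask are simulated with constants of no real substance.)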